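**Plan**

- Cuts: (a) C2'–C3' of the side chain, separating a chroman-2-ylethyl unit from a 14-carbon (E)-alkenyl iodide; (b) O1–C2 and C1'–C2' together, opening the pyran ring to a 2-(3-methylbut-3-enyl)phenol, CO and methanol; (c) the benzylic C–C bond of the homoallyl arm.
- Forward, first part: 2,5-dimethylhydroquinone is methylated, chloromethylated and coupled with a methallyl Grignard reagent; oxidation to the quinone, reduction and monosilylation give the cyclisation substrate.
- Forward, second part: the pyran ring (the only ring made) closes with a one-carbon extension; the ester is reduced, converted to the iodide and coupled as its zinc reagent with the alkenyl iodide built from geranyl bromide; desilylation ends the route.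
- Enabling feature: C2 of the pyran ring is a quaternary carbon bearing O1, so the alkylpalladium formed on C1' when O1 adds to the 1,1-disubstituted alkene has no β-hydrogen and lives long enough to take up CO.
- Stereochemistry: C2 comes from the axially chiral bis(oxazoline) ligand on palladium in the ring closure; (E)-C3'=C4' comes from syn-carboalumination, (E)-C7'=C8' from geranyl bromide, and the cross-coupling retains both.

Key step: step 7

Numbering: chroman = 3,4-dihydro-2H-chromene (O1, C2–C4, C4a, C5–C8, C8a); side-chain carbons are C1', C2' and so on, counted from C2.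

Assumption: (S,S)-Bn-BOXAX, (S)-2,2'-bis[(4S)-4-benzyl-4,5-dihydrooxazol-2-yl]-1,1'-binaphthyl, a separately prepared ligand used in catalytic amount, is assumed to favour the alkene face that leads to the (2S)-acetate; if a trial run shows the opposite sense, the (R,R)-ligand is used.

**Route**

Step 1
Reactants: 1 2,5-dimethylbenzene-1,4-diol (2,5-dimethylhydroquinone)
Product: 2 1,4-dimethoxy-2,5-dimethylbenzene
Conditions: MeI, K2CO3, acetone, reflux, N2
Reagents that add atoms: iodomethane CI
Why: Williamson O-methylation of both phenoxide oxygens by SN2 on iodomethane masks the hydroquinone as a dimethyl ether that tolerates the electrophilic and organometallic steps ahead and can later be removed oxidatively.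

Step 2
Reactants: 2 1,4-dimethoxy-2,5-dimethylbenzene
Product: 3 3-(chloromethyl)-1,4-dimethoxy-2,5-dimethylbenzene
Conditions: (CH2O)n (1 equiv), conc. aq. HCl, HCl gas, 1,4-dioxane, 20–40 °C
Reagents that add atoms: formaldehyde (as paraformaldehyde) C=O; hydrogen chloride Cl
Why: Blanc chloromethylation (electrophilic aromatic substitution by protonated formaldehyde, then chloride capture of the benzylic cation) occurs at one of the two equivalent free ring positions of the activated arene, and one equivalent of formaldehyde plus the slight deactivation by the first CH2Cl group should hold it at the mono stage.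

Step 3
Reactants: 3 3-(chloromethyl)-1,4-dimethoxy-2,5-dimethylbenzene; 4 3-chloro-2-methylprop-1-ene
Product: 6 1,4-dimethoxy-2,5-dimethyl-3-(3-methylbut-3-enyl)benzene, via methallylmagnesium chloride 5 (not isolated)
Conditions: Mg turnings, THF, 0 °C (slow addition of 4); then 3, THF, 0 °C to rt
Reagents that add atoms: none
Why: Uncatalysed Grignard coupling of an allylic magnesium reagent with a benzylic chloride is a dependable substitution, and because the methallyl unit is symmetric, direct and allyl-transposed attack give the same 3-methylbut-3-enyl arm.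

Step 4
Reactants: 6 1,4-dimethoxy-2,5-dimethyl-3-(3-methylbut-3-enyl)benzene
Product: 7 2,5-dimethyl-3-(3-methylbut-3-enyl)cyclohexa-2,5-diene-1,4-dione
Conditions: (NH4)2Ce(NO3)6 (2.2 equiv), MeCN–H2O, 0 °C
Reagents that add atoms: water O
Why: Oxidative demethylation of a 1,4-dimethoxyarene by tetravalent cerium runs through the arene radical cation, attack of water at the methoxy-bearing carbons and loss of methanol, and at 0 °C it is fast enough that the isolated 1,1-disubstituted alkene should be neither oxidised nor hydrated.

Step 5
Reactants: 7 2,5-dimethyl-3-(3-methylbut-3-enyl)cyclohexa-2,5-diene-1,4-dione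
Product: 8 2,5-dimethyl-3-(3-methylbut-3-enyl)benzene-1,4-diol
Conditions: Na2S2O4, Et2O–H2O, rt, argon
Reagents that add atoms: none
Why: Two-electron quinone reduction by dithionite in a two-phase system is a standard way to the hydroquinone and leaves the alkene untouched.

Step 6
Reactants: 8 2,5-dimethyl-3-(3-methylbut-3-enyl)benzene-1,4-diol
Product: 9 3,6-dimethyl-2-(3-methylbut-3-enyl)-4-(triisopropylsilyloxy)phenol
Conditions: i-Pr3SiCl (1.05 equiv), imidazole, DMF, 0 °C, argon
Reagents that add atoms: chlorotriisopropylsilane CC(C)[Si](Cl)(C(C)C)C(C)C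
Why: Sterically controlled monosilylation is expected because one hydroxyl lies between a methyl group and a ring hydrogen while the other lies between a methyl group and the homoallyl arm, so the bulky silyl chloride should take the former and leave the hydroxyl needed for ring closure free.

Step 7
Reactants: 9 3,6-dimethyl-2-(3-methylbut-3-enyl)-4-(triisopropylsilyloxy)phenol; 10 carbon monoxide; 11 methanol
Product: 12 methyl 2-[(2S)-2,5,8-trimethyl-6-(triisopropylsilyloxy)chroman-2-yl]acetate
Conditions: Pd(OCOCF3)2 (5 mol %), (S,S)-Bn-BOXAX (20 mol %), p-benzoquinone (4 equiv), CO (1 atm), MeOH, rt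
Reagents that add atoms: carbon monoxide [C-]#[O+]; methanol CO
Why: The complex of Pd(OCOCF3)2 with the bis(oxazoline) binds the 1,1-disubstituted alkene, the phenol oxygen adds to its internal carbon (oxypalladation, O1–C2), and the alkylpalladium on C1', which has no β-hydrogen because C2 is quaternary, inserts CO and is cleaved by methanol to the methyl ester (C1'–C2'), after which p-benzoquinone returns zerovalent palladium to the divalent state. The closest known reaction type is the enantioselective domino Wacker cyclisation–methoxycarbonylation of 2-(3-methylbut-3-enyl)phenols under divalent palladium with binaphthyl bis(oxazoline) ligands, and 9 is a 3,6-dimethyl-4-silyloxy member of that class. The pyran ring closes in the 6-exo-trig mode by C–O bond formation. The C2 stereocentre is set under catalyst control, the axially chiral ligand choosing the alkene enantioface that the oxygen attacks, and the (2S)-acetate has the spatial arrangement of the (2R)-target because the CIP ranks of C3 and the side chain change places once the chain is extended. The step needs attack by the right oxygen at the internal alkene carbon and carbonylation ahead of any elimination: the silyl ether leaves a single free hydroxyl, the tether length and the Markovnikov polarisation of the alkene direct that oxygen to the internal carbon, and the absence of a β-hydrogen leaves CO insertion as the productive path.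

Step 8
Reactants: 12 methyl 2-[(2S)-2,5,8-trimethyl-6-(triisopropylsilyloxy)chroman-2-yl]acetate
Product: 13 2-[(2S)-2,5,8-trimethyl-6-(triisopropylsilyloxy)chroman-2-yl]ethanol
Conditions: LiAlH4, Et2O, 0 °C
Reagents that add atoms: none
Why: Hydride reduction of the methyl ester by LiAlH4 gives the primary alcohol without touching the aryl silyl ether or the ether-type quaternary stereocentre.

Step 9
Reactants: 13 2-[(2S)-2,5,8-trimethyl-6-(triisopropylsilyloxy)chroman-2-yl]ethanol
Product: 14 (2S)-2-(2-iodoethyl)-2,5,8-trimethyl-6-(triisopropylsilyloxy)chroman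
Conditions: I2, PPh3, imidazole, CH2Cl2, 0 °C to rt (I2 premixed with PPh3)
Reagents that add atoms: iodine II
Why: Appel-type iodination converts the primary alcohol through its alkoxyphosphonium salt into the iodide by SN2 displacement at C2', remote from the stereocentre, and premixing iodine with the phosphine keeps free iodine away from the electron-rich arene.

Step 10
Reactants: 15 geranyl bromide; 16 trimethyl(prop-1-ynyl)silane
Product: 18 [(5E)-6,10-dimethylundeca-5,9-dien-1-ynyl]trimethylsilane, via lithiated silylpropyne 17 (not isolated)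
Conditions: n-BuLi, THF, −78 °C (16); then 15, −78 °C to rt
Reagents that add atoms: none
Why: Deprotonation of the silylpropyne gives a propargylic lithium reagent whose silyl group enforces propargyl instead of allenyl reactivity, and its SN2 alkylation by the primary allylic bromide keeps the (E)-trisubstituted alkene of the geranyl unit.

Step 11
Reactants: 18 [(5E)-6,10-dimethylundeca-5,9-dien-1-ynyl]trimethylsilane
Product: 19 (5E)-6,10-dimethylundeca-5,9-dien-1-yne
Conditions: K2CO3 (0.2 equiv), MeOH, rt
Reagents that add atoms: none
Why: Carbonate-catalysed methanolysis of the alkynyl C–Si bond (protodesilylation) frees the terminal alkyne without affecting the trisubstituted alkenes.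

Step 12
Reactants: 19 (5E)-6,10-dimethylundeca-5,9-dien-1-yne
Product: 21 (1E,5E)-1-iodo-2,6,10-trimethylundeca-1,5,9-triene, via alkenyldimethylalane 20 (not isolated)
Conditions: Me3Al (2 equiv), Cp2ZrCl2 (0.25 equiv), CH2Cl2, 0 °C to rt; then I2, THF, −30 to 0 °C
Reagents that add atoms: trimethylaluminium C[Al](C)C; iodine II
Why: Zirconium-catalysed methylalumination of the terminal alkyne (Negishi carboalumination) adds methyl and aluminium syn with aluminium on the terminal carbon, and iodinolysis of the C–Al bond with retention gives the (E)-alkenyl iodide that carries the future C3'=C4' geometry.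

Step 13
Reactants: 14 (2S)-2-(2-iodoethyl)-2,5,8-trimethyl-6-(triisopropylsilyloxy)chroman; 21 (1E,5E)-1-iodo-2,6,10-trimethylundeca-1,5,9-triene
Product: 23 (2R)-2,5,8-trimethyl-2-[(3E,7E)-4,8,12-trimethyltrideca-3,7,11-trienyl]-6-(triisopropylsilyloxy)chroman, via alkylzinc iodide 22 (not isolated)
Conditions: Zn dust (activated by BrCH2CH2Br and Me3SiCl), LiCl, THF, 40 °C (14); then 21, Pd(PPh3)4 (5 mol %), THF, rt to 40 °C
Reagents that add atoms: none
Why: In this Negishi sp3–sp2 cross-coupling, LiCl-assisted insertion of zinc into the primary C–I bond gives an alkylzinc iodide too unreactive to expel the γ-aryloxy group or attack the silyl ether, and its palladium-catalysed coupling with the alkenyl iodide forms C2'–C3' with retention of the (E) geometry.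

Step 14
Reactants: 23 (2R)-2,5,8-trimethyl-2-[(3E,7E)-4,8,12-trimethyltrideca-3,7,11-trienyl]-6-(triisopropylsilyloxy)chroman
Product: 24 (2R)-2,5,8-trimethyl-2-[(3E,7E)-4,8,12-trimethyltrideca-3,7,11-trienyl]chroman-6-ol
Conditions: Bu4NF, THF, 0 °C; aqueous work-up
Reagents that add atoms: none
Why: Fluoride-induced desilylation of the aryl silyl ether, driven by the strength of the Si–F bond, releases the phenol under conditions that leave the three alkenes and the C2 stereocentre unchanged.

**Compound list**

1 | 2,5-dimethylbenzene-1,4-diol (2,5-dimethylhydroquinone) | Cc1cc(O)c(C)cc1O | starting material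
2 | 1,4-dimethoxy-2,5-dimethylbenzene | COc1cc(C)c(OC)cc1C | intermediate
3 | 3-(chloromethyl)-1,4-dimethoxy-2,5-dimethylbenzene | COc1cc(C)c(OC)c(CCl)c1C | intermediate
4 | 3-chloro-2-methylprop-1-ene | C=C(C)CCl | starting material
5 | (2-methylprop-2-enyl)magnesium chloride | C=C(C)C[Mg]Cl | intermediate
6 | 1,4-dimethoxy-2,5-dimethyl-3-(3-methylbut-3-enyl)benzene | COc1cc(C)c(OC)c(CCC(C)=C)c1C | intermediate
7 | 2,5-dimethyl-3-(3-methylbut-3-enyl)cyclohexa-2,5-diene-1,4-dione | C=C(C)CCC1=C(C)C(=O)C=C(C)C1=O | intermediate
8 | 2,5-dimethyl-3-(3-methylbut-3-enyl)benzene-1,4-diol | C=C(C)CCc1c(C)c(O)cc(C)c1O | intermediate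
9 | 3,6-dimethyl-2-(3-methylbut-3-enyl)-4-(triisopropylsilyloxy)phenol | C=C(C)CCc1c(C)c(O[Si](C(C)C)(C(C)C)C(C)C)cc(C)c1O | intermediate
10 | carbon monoxide | [C-]#[O+] | starting material
11 | methanol | CO | starting material
12 | methyl 2-[(2S)-2,5,8-trimethyl-6-(triisopropylsilyloxy)chroman-2-yl]acetate | COC(=O)C[C@]1(C)CCc2c(C)c(O[Si](C(C)C)(C(C)C)C(C)C)cc(C)c2O1 | intermediate
13 | 2-[(2S)-2,5,8-trimethyl-6-(triisopropylsilyloxy)chroman-2-yl]ethanol | OCC[C@]1(C)CCc2c(C)c(O[Si](C(C)C)(C(C)C)C(C)C)cc(C)c2O1 | intermediate
14 | (2S)-2-(2-iodoethyl)-2,5,8-trimethyl-6-(triisopropylsilyloxy)chroman | ICC[C@]1(C)CCc2c(C)c(O[Si](C(C)C)(C(C)C)C(C)C)cc(C)c2O1 | intermediate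
15 | geranyl bromide, (2E)-1-bromo-3,7-dimethylocta-2,6-diene | CC(C)=CCC/C(C)=C/CBr | starting material
16 | trimethyl(prop-1-ynyl)silane | CC#C[Si](C)(C)C | starting material
17 | [3-(trimethylsilyl)prop-2-ynyl]lithium | [Li]CC#C[Si](C)(C)C | intermediate
18 | [(5E)-6,10-dimethylundeca-5,9-dien-1-ynyl]trimethylsilane | CC(C)=CCC/C(C)=C/CCC#C[Si](C)(C)C | intermediate
19 | (5E)-6,10-dimethylundeca-5,9-dien-1-yne | CC(C)=CCC/C(C)=C/CCC#C | intermediate
20 | dimethyl[(1E,5E)-2,6,10-trimethylundeca-1,5,9-trienyl]alumane | CC(C)=CCC/C(C)=C/CC/C(C)=C/[Al](C)C | intermediate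
21 | (1E,5E)-1-iodo-2,6,10-trimethylundeca-1,5,9-triene | CC(C)=CCC/C(C)=C/CC/C(C)=C/I | intermediate
22 | {2-[(2S)-2,5,8-trimethyl-6-(triisopropylsilyloxy)chroman-2-yl]ethyl}zinc iodide | I[Zn]CC[C@]1(C)CCc2c(C)c(O[Si](C(C)C)(C(C)C)C(C)C)cc(C)c2O1 | intermediate
23 | (2R)-2,5,8-trimethyl-2-[(3E,7E)-4,8,12-trimethyltrideca-3,7,11-trienyl]-6-(triisopropylsilyloxy)chroman | CC(C)=CCC/C(C)=C/CC/C(C)=C/CC[C@]1(C)CCc2c(C)c(O[Si](C(C)C)(C(C)C)C(C)C)cc(C)c2O1 | intermediate
24 | (2R)-2,5,8-trimethyl-2-[(3E,7E)-4,8,12-trimethyltrideca-3,7,11-trienyl]chroman-6-ol (β-tocotrienol) | CC(C)=CCC/C(C)=C/CC/C(C)=C/CC[C@]1(C)CCc2c(C)c(O)cc(C)c2O1 | target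

**Count and risks**

Total step count: 14. Longest linear sequence: 11 (steps 1–9, 13 and 14); steps 10–12 are a three-step branch to the alkenyl iodide.

Steps most likely to fail:

1. Step 7. CO competes with the bis(oxazoline) for the metal and can reduce divalent palladium. Part of the oxypalladation may then run on ligand-free palladium, eroding enantioface selectivity, or the catalyst may precipitate before it turns over. The fallback sets out from 9 and runs the same oxypalladation without CO, intercepting the alkylpalladium with an alkene instead (domino Wacker–Heck reaction: methyl acrylate, Pd(OCOCF3)2, (S,S)-Bn-BOXAX, p-benzoquinone, CH2Cl2, rt). This should give methyl (2E)-4-[(2S)-2,5,8-trimethyl-6-(triisopropylsilyloxy)chroman-2-yl]but-2-enoate F1. Lemieux–Johnson cleavage of the enoate alkene (catalytic OsO4, NaIO4, 2,6-lutidine, dioxane–H2O) would give 2-[(2S)-2,5,8-trimethyl-6-(triisopropylsilyloxy)chroman-2-yl]acetaldehyde F2. NaBH4 in MeOH reduces it to 13, where the route is rejoined; 12 and step 8 are bypassed.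

2. Step 13. Zinc insertion into the iodide may be sluggish or incomplete, and at the coupling stage β-hydride elimination from the alkylpalladium intermediate or homocoupling of the alkenyl iodide may compete. The fallback sets out from 14 and generates the nucleophile by hydroboration instead of metal insertion. E2 elimination with t-BuOK in THF gives (2S)-2-ethenyl-2,5,8-trimethyl-6-(triisopropylsilyloxy)chroman F3. 9-BBN-H in THF adds boron to the terminal vinyl carbon to give 9-{2-[(2R)-2,5,8-trimethyl-6-(triisopropylsilyloxy)chroman-2-yl]ethyl}-9-borabicyclo[3.3.1]nonane F4; the descriptor changes by CIP rank only. B-alkyl Suzuki–Miyaura coupling of F4 with 21 (PdCl2(dppf), aqueous K3PO4, THF–DMF, rt to 50 °C) comes back to the route at 23.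

3. Step 6. Site discrimination between the two hydroxyls may be incomplete (silylation of the hindered oxygen, bis-silylation), and the hydroquinone may be oxidised back to the quinone by air. The fallback sets out from 1, needs no site selection, and replaces steps 1–6.
   - One equivalent of i-Pr3SiCl with imidazole in DMF gives statistically 2,5-dimethyl-4-(triisopropylsilyloxy)phenol F5; the two hydroxyls of 1 are equivalent, and unreacted 1 is recycled.
   - Mannich aminomethylation (aqueous CH2O, Me2NH, EtOH, reflux) at the only free position ortho to the hydroxyl gives 2-[(dimethylamino)methyl]-3,6-dimethyl-4-(triisopropylsilyloxy)phenol F6.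
   - MeI converts it into [2-hydroxy-3,6-dimethyl-5-(triisopropylsilyloxy)phenyl]methyl-trimethylammonium iodide F7.
   - With an excess of 5 (made from 4 as in step 3) in THF, the phenoxide expels the amine to the ortho-quinone methide 2,5-dimethyl-6-methylidene-4-(triisopropylsilyloxy)cyclohexa-2,4-dien-1-one F8. A further equivalent of 5 adds to its exocyclic methylene, and the sequence comes back to the route at 9.
   - It is shorter on paper but is held in reserve because it trades one selectivity question for a statistical protection and a less general quinone methide alkylation.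

**Further compounds**

F1 | step 7 | methyl (2E)-4-[(2S)-2,5,8-trimethyl-6-(triisopropylsilyloxy)chroman-2-yl]but-2-enoate | COC(=O)/C=C/C[C@]1(C)CCc2c(C)c(O[Si](C(C)C)(C(C)C)C(C)C)cc(C)c2O1
F2 | step 7 | 2-[(2S)-2,5,8-trimethyl-6-(triisopropylsilyloxy)chroman-2-yl]acetaldehyde | O=CC[C@]1(C)CCc2c(C)c(O[Si](C(C)C)(C(C)C)C(C)C)cc(C)c2O1
F3 | step 13 | (2S)-2-ethenyl-2,5,8-trimethyl-6-(triisopropylsilyloxy)chroman | C=C[C@]1(C)CCc2c(C)c(O[Si](C(C)C)(C(C)C)C(C)C)cc(C)c2O1
F4 | step 13 | 9-{2-[(2R)-2,5,8-trimethyl-6-(triisopropylsilyloxy)chroman-2-yl]ethyl}-9-borabicyclo[3.3.1]nonane | C1CCC2CCCC1B2CC[C@]3(C)CCc4c(C)c(O[Si](C(C)C)(C(C)C)C(C)C)cc(C)c4O3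
F5 | step 6 | 2,5-dimethyl-4-(triisopropylsilyloxy)phenol | Cc1cc(O[Si](C(C)C)(C(C)C)C(C)C)c(C)cc1O
F6 | step 6 | 2-[(dimethylamino)methyl]-3,6-dimethyl-4-(triisopropylsilyloxy)phenol | CN(C)Cc1c(C)c(O[Si](C(C)C)(C(C)C)C(C)C)cc(C)c1O
F7 | step 6 | [2-hydroxy-3,6-dimethyl-5-(triisopropylsilyloxy)phenyl]methyl-trimethylammonium iodide | C[N+](C)(C)Cc1c(C)c(O[Si](C(C)C)(C(C)C)C(C)C)cc(C)c1O.[I-]
F8 | step 6 | 2,5-dimethyl-6-methylidene-4-(triisopropylsilyloxy)cyclohexa-2,4-dien-1-one | C=C1C(C)=C(O[Si](C(C)C)(C(C)C)C(C)C)C=C(C)C1=O
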